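The data are simulated for substances that don't exist; the scatter is artificial.

Two questions came before the meeting on this flask: how much electrophile has reacted at 10 d, and what share of the unused nucleophile is still free.

- elm: electrophile 0.050 M; nucleophile 0.15 M; free base 0.15 M; the very flask that is asked about, followed so far
- flask: electrophile 0.050 M; nucleophile 0.150 M; free base 0.150 M; time 10 d

elm run (percent of the electrophile charged)

| time / h | electrophile / % | product / % |
|---|---|---|
| 4.00 | 92.6 | 7.6 |
| 8.00 | 84.8 | 13.7 |
| 20.0 | 70.3 | 31.2 |
| 50.0 | 44.2 | 54.8 |

(scatter of a reading: 0.5 percentage points)

- part of the electrophile that has reacted at 10 d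
- share of the unused nucleophile that is free and not bound as protonated nucleophile, at 10 d

- what is said of product includes crystals
- crystals is a solid; its amount is given per volume of the solution
- candidate steps: electrophile + nucleophile -> acid set free + product; nucleophile + acid set free <-> protonated nucleophile; acid set free + free base <-> salt of the base; crystals <-> product
- the earlier runs do not show how much of nucleophile is bound; that part of a forecast is a guess

The chair noted that the elm run is this very flask followed so far, so its constant needs no transfer. The kineticist proposed treating the binding of acid set free as instantaneous and asking who catches it: if the free base does, each electrophile reacted costs one nucleophile, and if the nucleophile does, two.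

The analyst reckoned the second-order constant both ways. One-for-one it falls from 0.00235 M⁻¹ min⁻¹ at 8.00 h to 0.00204 M⁻¹ min⁻¹ at 50.0 h. Two-for-one it reads 0.00242 M⁻¹ min⁻¹, then 0.00234 M⁻¹ min⁻¹. The meeting kept this last reading as the two-for-one constant, the rate constant when each electrophile reacted removes two nucleophile. The chair warned that the split of the acid stays a guess.

In this flask two nucleophile per electrophile charged take 0.100 M, less than the 0.150 M of nucleophile charged, so even on that count the electrophile is the limiting reagent. Integrating with that constant, I reckon 93.0 % reacted and 55.1 % free.

The forecast stands at 96 % and 90 %, on the ground that “the free base takes most of the acid”, and its free share lies above mine.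

The flask gives 93.5 % reacted and 61.2 % free.

    electrophile + nucleophile → acid set free + product (k = 0.00229 M⁻¹ min⁻¹)
    nucleophile + acid set free ⇌ protonated nucleophile, settled at all times (K = 2000 M⁻¹)
    acid set free + free base ⇌ salt of the base, settled at all times (K = 140 M⁻¹)
    crystals ⇌ product, rate k4*(cs4 - [product]) while solid is left; crystals form when [product] > cs4 (solubility = 25.0 mM, k = 0.133 min⁻¹)

At 10.0 d this flask holds 0.0401 M protonated nucleophile against 0.00638 M salt of the base, so more of the acid set free sits on the nucleophile than on the free base. Carried to the neighbour flask charged with 0.020 M of electrophile, the constant 0.00234 M⁻¹ min⁻¹ gives 1.81 % electrophile left and 84.9 % free at 10 d, and that neighbour holds 1.9 % and 86.3 %.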